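**Retrosynthetic overview**

1. The target is a cyclohex-2-en-1-one (C1 carbonyl, C2=C3, C4 secondary carbinol, C5 tertiary carbinol carrying the (8Z)-heptadec-8-enyl chain, C6 methylene) with a cis-4,5-diol, (4R,5S). The strategy rests on the C4–C5 ring bond, which joins two oxygen-bearing carbons, and on C5 plus its chain being the intact C18 skeleton of oleic acid (C5 = carboxyl carbon).
2. The target is traced back to the spiro-dithiane α-ketol 15 (C1 masked as a 1,3-dithiane, C4 a ketone, C5 the tertiary carbinol) by dithiane hydrolysis, desilylation, substrate-controlled C4 reduction and C2–C3 desaturation.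
3. Key disconnection: C4–C5 of 15, a carbene-catalysed crossed benzoin in which the C4 aldehyde of acyclic keto-aldehyde 13 acts as acyl anion toward the C5 oleoyl ketone.
4. 13 comes from ynone 8 and propane-1,3-dithiol (double conjugate addition places the dithiane at C1). 8 comes from the oleic acid Weinreb amide 3 and silyl-protected pent-4-yn-1-ol 5 (C5–C6 bond).
5. Ring order: the dithiane heterocycle first (step 4), then the only carbocycle (step 7).

Key step: step 7

Assumption: the (5aS,10bR) triazolium salt is taken to favour the ketone enantioface that leads to the (8S)-ketol; should the sense of induction prove opposite, the (5aR,10bS) salt from the equally available antipodal aminoindanol is used with no other change.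

**Route**

Step 1
Reactants: 1 oleic acid
Product: 3 (9Z)-N-methoxy-N-methyloctadec-9-enamide, via oleoyl chloride 2 (not isolated)
Conditions: (COCl)2, DMF (cat.), CH2Cl2, 0 °C → rt; then MeNH(OMe)·HCl, Et3N, 0 °C → rt
Reagents that add atoms: N,O-dimethylhydroxylamine hydrochloride, CNOC.Cl
Why: Vilsmeier-catalysed conversion of the acid into its chloride followed by N-acylation of N,O-dimethylhydroxylamine (Weinreb amide formation) touches only the carboxyl group, so the isolated Z-alkene keeps its geometry.

Step 2
Reactants: 4 pent-4-yn-1-ol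
Product: 5 tert-butyl(dimethyl)(pent-4-yn-1-yloxy)silane
Conditions: t-BuMe2SiCl, imidazole, CH2Cl2, 0 °C → rt
Reagents that add atoms: tert-butyl(chloro)dimethylsilane, CC(C)(C)[Si](C)(C)Cl
Why: Imidazole-mediated O-silylation of a primary alcohol is selective and leaves the terminal alkyne C–H free for the metalation of step 3.

Step 3
Reactants: 5 tert-butyl(dimethyl)(pent-4-yn-1-yloxy)silane; 3 (9Z)-N-methoxy-N-methyloctadec-9-enamide
Product: 8 (14Z)-1-{[tert-butyl(dimethyl)silyl]oxy}tricos-14-en-4-yn-6-one, via lithium acetylide 6 (not isolated), via tetrahedral lithium adduct 7 (not isolated)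
Conditions: 5 (1.2 equiv), n-BuLi, THF, −78 °C; then 3, −78 → 0 °C; cold aq. NH4Cl
Reagents that add atoms: none
Why: In this Weinreb ketone synthesis the acetylide adds once to the amide and the lithium chelate 7 persists until the cold, mildly acidic quench, which prevents over-addition and keeps the liberated amine from adding to the ynone.

Step 4
Reactants: 8 (14Z)-1-{[tert-butyl(dimethyl)silyl]oxy}tricos-14-en-4-yn-6-one; 9 propane-1,3-dithiol
Product: 11 (10Z)-1-[2-(3-{[tert-butyl(dimethyl)silyl]oxy}propyl)-1,3-dithian-2-yl]nonadec-10-en-2-one, via monothiol vinyl sulfide 10 (not isolated)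
Conditions: 9 (1.1 equiv), NaOMe (1.3 equiv), MeOH/CH2Cl2 (4:1), −10 °C → rt; aq. NH4Cl
Reagents that add atoms: none
Why: Base-mediated double thia-Michael addition: the thiolate adds to the ynone β-carbon to give the β-sulfanyl enone 10, whose pendant thiol adds again at the same carbon in a 6-exo closure, so that the thermodynamically favoured β-keto-1,3-dithiane results and the carbon that becomes C1 is masked at the ketone oxidation level, while the unactivated Z-alkene is no acceptor.

Step 5
Reactants: 11 (10Z)-1-[2-(3-{[tert-butyl(dimethyl)silyl]oxy}propyl)-1,3-dithian-2-yl]nonadec-10-en-2-one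
Product: 12 (10Z)-1-[2-(3-hydroxypropyl)-1,3-dithian-2-yl]nonadec-10-en-2-one
Conditions: HF·pyridine, pyridine, THF, 0 °C → rt
Reagents that add atoms: none
Why: Fluoride cleaves the primary Si–O bond under weakly acidic buffered conditions (desilylation), which avoids enolising the β-keto dithiane toward retro-Michael opening and leaves thioacetal, ketone and alkene untouched.

Step 6
Reactants: 12 (10Z)-1-[2-(3-hydroxypropyl)-1,3-dithian-2-yl]nonadec-10-en-2-one
Product: 13 3-{2-[(10Z)-2-oxononadec-10-en-1-yl]-1,3-dithian-2-yl}propanal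
Conditions: SO3·pyridine, DMSO, i-Pr2NEt, CH2Cl2, 0 °C
Reagents that add atoms: none
Why: Parikh–Doering oxidation with activated DMSO stops at the aldehyde and, unlike iodine- or chromium-based oxidants, does not attack thioacetal sulfur; the keto-aldehyde is kept cold and used directly to forestall aldol self-condensation.

Step 7
Reactants: 13 3-{2-[(10Z)-2-oxononadec-10-en-1-yl]-1,3-dithian-2-yl}propanal
Product: 15 (8S)-8-[(8Z)-heptadec-8-en-1-yl]-8-hydroxy-1,5-dithiaspiro[5.5]undecan-9-one, via Breslow enaminol 14 (not isolated)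
Conditions: (5aS,10bR)-2-(pentafluorophenyl)-5a,10b-dihydro-4H,6H-indeno[2,1-b][1,2,4]triazolo[4,3-d][1,4]oxazin-2-ium tetrafluoroborate (20 mol %), Et3N (20 mol %), toluene (0.05 M), rt
Reagents that add atoms: none
Why: The triazolylidene released from the salt by Et3N adds to the aldehyde carbon of 13 (future C4) and proton transfer gives the Breslow enaminol 14, whose nucleophilic carbon attacks the oleoyl ketone carbon (future C5); proton transfer and expulsion of the carbene then deliver the α-ketol 15. This is the carbene-catalysed intramolecular crossed aldehyde–ketone benzoin reaction, established for aliphatic keto-aldehydes that give six-membered tertiary α-hydroxy ketones. The cyclohexanone ring closes in 6-exo-trig fashion, the attacked ketone C=O lying outside the forming ring. The single new stereocentre, C8 of 15 (C5 of the target), is set by the aminoindanol-derived carbene, which in the hydrogen-bonded cyclic transition state presents the enaminol to one enantioface of the ketone, the dithiane-bearing tether and the linear chain occupying different regions of the catalyst pocket. Chemoselectivity comes from the substrate: only the aldehyde can become the acyl-anion equivalent, only one ketone lies within reach, the C1 carbonyl is masked as a dithiane that also favours closure through the gem-disubstituent effect, and the Z-alkene is inert to carbene and amine. The selectivity that has to be earned is ketone enantioface discrimination and rate over amine-mediated aldol cyclisation, for which the rigid, electron-poor N-pentafluorophenyl catalyst and a weak base are chosen.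

Step 8
Reactants: 15 (8S)-8-[(8Z)-heptadec-8-en-1-yl]-8-hydroxy-1,5-dithiaspiro[5.5]undecan-9-one
Product: 16 (8S)-8-[(8Z)-heptadec-8-en-1-yl]-8-[(triethylsilyl)oxy]-1,5-dithiaspiro[5.5]undecan-9-one
Conditions: Et3SiOTf, 2,6-lutidine, CH2Cl2, −78 → 0 °C
Reagents that add atoms: triethylsilyl trifluoromethanesulfonate, CC[Si](CC)(CC)OS(=O)(=O)C(F)(F)F
Why: Silyl triflate with a hindered pyridine base silylates the tertiary carbinol (O-silylation) without enolising the ketone or risking α-ketol rearrangement at low temperature; the ether masks the acidic OH for step 9 and provides the non-chelating axial group that directs step 11, the C8 configuration being untouched.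

Step 9
Reactants: 16 (8S)-8-[(8Z)-heptadec-8-en-1-yl]-8-[(triethylsilyl)oxy]-1,5-dithiaspiro[5.5]undecan-9-one
Product: 18 (8S)-8-[(8Z)-heptadec-8-en-1-yl]-10-(phenylselanyl)-8-[(triethylsilyl)oxy]-1,5-dithiaspiro[5.5]undecan-9-one (C10 epimer mixture), via lithium enolate 17 (not isolated)
Conditions: LiN(i-Pr)2, THF, −78 °C; then PhSeBr (1.05 equiv), −78 °C
Reagents that add atoms: phenylselanyl bromide, Br[Se]c1ccccc1
Why: Deprotonation can occur only at C10 because the other α-carbon (C8) is quaternary, and the lithium enolate is selenenylated at carbon (enolate α-selenenylation) far faster than PhSeBr adds to the remote alkene when the reagent is added to the cold enolate in slight excess only; the new C10 centre is removed in step 10, so its configuration is immaterial.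

Step 10
Reactants: 18 (8S)-8-[(8Z)-heptadec-8-en-1-yl]-10-(phenylselanyl)-8-[(triethylsilyl)oxy]-1,5-dithiaspiro[5.5]undecan-9-one (C10 epimer mixture)
Product: 20 (8S)-8-[(8Z)-heptadec-8-en-1-yl]-8-[(triethylsilyl)oxy]-1,5-dithiaspiro[5.5]undec-10-en-9-one, via selenoxide 19 (not isolated)
Conditions: 3-chloroperoxybenzoic acid (1.0 equiv), CH2Cl2, −78 °C; then i-Pr2NH, −78 °C → rt
Reagents that add atoms: none
Why: Selenium is oxidised much faster than thioacetal sulfur or an isolated alkene by one equivalent of peracid at −78 °C, and the selenoxide then undergoes syn-elimination toward the only β-hydrogens (C11) on warming, the amine scavenging benzeneselenenic acid, to give the conjugated enone with C8 unaffected.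

Step 11
Reactants: 20 (8S)-8-[(8Z)-heptadec-8-en-1-yl]-8-[(triethylsilyl)oxy]-1,5-dithiaspiro[5.5]undec-10-en-9-one
Product: 21 (8S,9R)-8-[(8Z)-heptadec-8-en-1-yl]-8-[(triethylsilyl)oxy]-1,5-dithiaspiro[5.5]undec-10-en-9-ol
Conditions: NaBH4, CeCl3·7H2O, MeOH, −78 °C
Reagents that add atoms: none
Why: Luche reduction delivers hydride 1,2 to the enone; in the half-chair the C8 chain lies pseudo-equatorial and the C8–OSiEt3 bond pseudo-axial (the smaller group, and the one that suffers less from the syn-axial dithiane sulfur), so hydride enters along the axial trajectory antiperiplanar to that C–O bond, on the face opposite the silyloxy group (Felkin–Anh polar model), which places the new C9 hydroxyl cis to the C8 oxygen and sets C9 as R.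

Step 12
Reactants: 21 (8S,9R)-8-[(8Z)-heptadec-8-en-1-yl]-8-[(triethylsilyl)oxy]-1,5-dithiaspiro[5.5]undec-10-en-9-ol
Product: 22 (4R,5S)-5-[(8Z)-heptadec-8-en-1-yl]-4-hydroxy-5-[(triethylsilyl)oxy]cyclohex-2-en-1-one
Conditions: PhI(OCOCF3)2, NaHCO3, MeCN/H2O (9:1), 0 °C
Reagents that add atoms: water, O
Why: Oxidative hydrolysis of the thioacetal: the iodane activates sulfur, the allylically stabilised thionium ion is captured by water and the second C–S bond is cleaved likewise, a reaction that is complete within minutes at 0 °C, tolerates alkenes and free alcohols, and under bicarbonate buffering should not trigger β-elimination of the C5 oxygen; neither stereocentre is involved.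

Step 13
Reactants: 22 (4R,5S)-5-[(8Z)-heptadec-8-en-1-yl]-4-hydroxy-5-[(triethylsilyl)oxy]cyclohex-2-en-1-one
Product: 23 (4R,5S)-5-[(8Z)-heptadec-8-en-1-yl]-4,5-dihydroxycyclohex-2-en-1-one
Conditions: HF·pyridine, pyridine, THF, 0 °C → rt
Reagents that add atoms: none
Why: Fluoride-mediated desilylation under pyridine-buffered, weakly acidic conditions removes the triethylsilyl group without the basic conditions that would cause E1cB loss of the β-oxygen and aromatisation of the 4,5-dihydroxycyclohexenone, and the C4 and C5 configurations are unchanged.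

**Compound list**

1 | oleic acid | CCCCCCCC/C=C\CCCCCCCC(=O)O | starting material
2 | (9Z)-octadec-9-enoyl chloride | CCCCCCCC/C=C\CCCCCCCC(=O)Cl | intermediate
3 | (9Z)-N-methoxy-N-methyloctadec-9-enamide | CCCCCCCC/C=C\CCCCCCCC(=O)N(C)OC | intermediate
4 | pent-4-yn-1-ol | C#CCCCO | starting material
5 | tert-butyl(dimethyl)(pent-4-yn-1-yloxy)silane | C#CCCCO[Si](C)(C)C(C)(C)C | intermediate
6 | [5-{[tert-butyl(dimethyl)silyl]oxy}pent-1-yn-1-yl]lithium | [Li]C#CCCCO[Si](C)(C)C(C)(C)C | intermediate
7 | lithium (14Z)-1-{[tert-butyl(dimethyl)silyl]oxy}-6-[methoxy(methyl)amino]tricos-14-en-4-yn-6-olate | CCCCCCCC/C=C\CCCCCCCC(O[Li])(C#CCCCO[Si](C)(C)C(C)(C)C)N(C)OC | intermediate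
8 | (14Z)-1-{[tert-butyl(dimethyl)silyl]oxy}tricos-14-en-4-yn-6-one | CCCCCCCC/C=C\CCCCCCCC(=O)C#CCCCO[Si](C)(C)C(C)(C)C | intermediate
9 | propane-1,3-dithiol | SCCCS | starting material
10 | (14Z)-1-{[tert-butyl(dimethyl)silyl]oxy}-4-[(3-sulfanylpropyl)sulfanyl]tricosa-4,14-dien-6-one (C4=C5 geometry mixed) | CCCCCCCC/C=C\CCCCCCCC(=O)C=C(SCCCS)CCCO[Si](C)(C)C(C)(C)C | intermediate
11 | (10Z)-1-[2-(3-{[tert-butyl(dimethyl)silyl]oxy}propyl)-1,3-dithian-2-yl]nonadec-10-en-2-one | CCCCCCCC/C=C\CCCCCCCC(=O)CC1(SCCCS1)CCCO[Si](C)(C)C(C)(C)C | intermediate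
12 | (10Z)-1-[2-(3-hydroxypropyl)-1,3-dithian-2-yl]nonadec-10-en-2-one | CCCCCCCC/C=C\CCCCCCCC(=O)CC1(SCCCS1)CCCO | intermediate
13 | 3-{2-[(10Z)-2-oxononadec-10-en-1-yl]-1,3-dithian-2-yl}propanal | CCCCCCCC/C=C\CCCCCCCC(=O)CC1(SCCCS1)CCC=O | intermediate
14 | Breslow enaminol: adduct of the (5aS,10bR)-2-(pentafluorophenyl)triazolylidene at the aldehyde carbon of 13 | OC(CCC5(SCCCS5)CC(=O)CCCCCCC/C=C\CCCCCCCC)=C1N(c2c(F)c(F)c(F)c(F)c2F)N=C2CO[C@H]3Cc4ccccc4[C@H]3N12 | intermediate
15 | (8S)-8-[(8Z)-heptadec-8-en-1-yl]-8-hydroxy-1,5-dithiaspiro[5.5]undecan-9-one | CCCCCCCC/C=C\CCCCCCC[C@]1(O)CC2(SCCCS2)CCC1=O | intermediate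
16 | (8S)-8-[(8Z)-heptadec-8-en-1-yl]-8-[(triethylsilyl)oxy]-1,5-dithiaspiro[5.5]undecan-9-one | CCCCCCCC/C=C\CCCCCCC[C@]1(O[Si](CC)(CC)CC)CC2(SCCCS2)CCC1=O | intermediate
17 | lithium enolate (C9–C10) of 16 | CCCCCCCC/C=C\CCCCCCC[C@]1(O[Si](CC)(CC)CC)CC2(SCCCS2)CC=C1O[Li] | intermediate
18 | (8S)-8-[(8Z)-heptadec-8-en-1-yl]-10-(phenylselanyl)-8-[(triethylsilyl)oxy]-1,5-dithiaspiro[5.5]undecan-9-one (C10 epimer mixture) | CCCCCCCC/C=C\CCCCCCC[C@]1(O[Si](CC)(CC)CC)CC2(SCCCS2)CC([Se]c3ccccc3)C1=O | intermediate
19 | (8S)-8-[(8Z)-heptadec-8-en-1-yl]-10-(phenylseleninyl)-8-[(triethylsilyl)oxy]-1,5-dithiaspiro[5.5]undecan-9-one | CCCCCCCC/C=C\CCCCCCC[C@]1(O[Si](CC)(CC)CC)CC2(SCCCS2)CC([Se](=O)c3ccccc3)C1=O | intermediate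
20 | (8S)-8-[(8Z)-heptadec-8-en-1-yl]-8-[(triethylsilyl)oxy]-1,5-dithiaspiro[5.5]undec-10-en-9-one | CCCCCCCC/C=C\CCCCCCC[C@]1(O[Si](CC)(CC)CC)CC2(SCCCS2)C=CC1=O | intermediate
21 | (8S,9R)-8-[(8Z)-heptadec-8-en-1-yl]-8-[(triethylsilyl)oxy]-1,5-dithiaspiro[5.5]undec-10-en-9-ol | CCCCCCCC/C=C\CCCCCCC[C@]1(O[Si](CC)(CC)CC)CC2(SCCCS2)C=C[C@H]1O | intermediate
22 | (4R,5S)-5-[(8Z)-heptadec-8-en-1-yl]-4-hydroxy-5-[(triethylsilyl)oxy]cyclohex-2-en-1-one | CCCCCCCC/C=C\CCCCCCC[C@]1(O[Si](CC)(CC)CC)CC(=O)C=C[C@H]1O | intermediate
23 | (4R,5S)-5-[(8Z)-heptadec-8-en-1-yl]-4,5-dihydroxycyclohex-2-en-1-one | CCCCCCCC/C=C\CCCCCCC[C@]1(O)CC(=O)C=C[C@H]1O | target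

**Step count and risks**

Total: 13 steps. Longest linear sequence: 12 steps (oleic acid through steps 1 and 3–13, or equally pent-4-yn-1-ol through steps 2–13).

Steps most likely to fail:

Step 7. The carbene may discriminate poorly between the two methylene-flanked faces of the C5 ketone, or the encumbered catalyst may add so slowly to this hindered dialkyl ketone that amine-mediated aldol cyclisation takes over. The fallback gives up catalyst control and sets out from 13. The small achiral carbene from 3-benzyl-5-(2-hydroxyethyl)-4-methylthiazolium chloride and DBU in t-BuOH at 40 °C would pass through the thiazolylidene Breslow enaminol of 13 F1 and close the same C4–C5 bond without stereocontrol to racemic 8-[(8Z)-heptadec-8-en-1-yl]-8-hydroxy-1,5-dithiaspiro[5.5]undecan-9-one F2. Preparative chromatography on an amylose tris(3,5-dimethylphenylcarbamate) stationary phase would then separate the enantiomers; the (8S)-enantiomer is 15, where the route is rejoined.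

Step 11. Facial selection by the ring conformation alone may be insufficient, so that hydride also enters syn to the silyloxy group and the trans-diol series forms. The fallback replaces substrate control by reagent control and sets out from 20. Corey–Bakshi–Shibata reduction with (S)-1-methyl-3,3-diphenyltetrahydro-1H,3H-pyrrolo[1,2-c][1,3,2]oxazaborole and 1,3,2-benzodioxaborole (catecholborane) in toluene at −78 °C should deliver hydride to the Si face of C9 if the fully substituted C8 flank binds as the large group (the antipodal oxazaborolidine is used if the vinyl flank dominates). It would give the catechol borate (8S,9R)-9-(1,3,2-benzodioxaborol-2-yloxy)-8-[(8Z)-heptadec-8-en-1-yl]-8-[(triethylsilyl)oxy]-1,5-dithiaspiro[5.5]undec-10-ene F4, hydrolysed on aqueous work-up to 21, where the route is rejoined. Catecholborane does not hydroborate the Z-alkene at this temperature.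

Step 10. Oxidation may not stop at selenium, giving S-oxidation of the dithiane or epoxidation of the Z-alkene, and the selenium electrophile of step 9 may add across the alkene. The fallback is an oxidant-free dehydrogenation that replaces steps 9 and 10 and sets out from 16. Its enolate 17 (LiN(i-Pr)2, THF, −78 °C) would be treated with N-tert-butylbenzenesulfinimidoyl chloride to give the α-sulfilimine adduct (8S)-10-(N-tert-butyl-S-phenylsulfinimidoyl)-8-[(8Z)-heptadec-8-en-1-yl]-8-[(triethylsilyl)oxy]-1,5-dithiaspiro[5.5]undecan-9-one F3. This should lose N-tert-butylbenzenesulfenamide by intramolecular syn-elimination on warming and so give 20 directly, where the route is rejoined.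

**Further compounds**

F1 | step 7 | Breslow enaminol: adduct of 3-benzyl-5-(2-hydroxyethyl)-4-methylthiazol-2-ylidene at the aldehyde carbon of 13 | OC(CCC5(SCCCS5)CC(=O)CCCCCCC/C=C\CCCCCCCC)=C1SC(CCO)=C(C)N1Cc2ccccc2
F2 | step 7 | racemic 8-[(8Z)-heptadec-8-en-1-yl]-8-hydroxy-1,5-dithiaspiro[5.5]undecan-9-one | CCCCCCCC/C=C\CCCCCCCC1(O)CC2(SCCCS2)CCC1=O
F3 | step 10 | (8S)-10-(N-tert-butyl-S-phenylsulfinimidoyl)-8-[(8Z)-heptadec-8-en-1-yl]-8-[(triethylsilyl)oxy]-1,5-dithiaspiro[5.5]undecan-9-one | CCCCCCCC/C=C\CCCCCCC[C@]1(O[Si](CC)(CC)CC)CC2(SCCCS2)CC(S(=NC(C)(C)C)c3ccccc3)C1=O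
F4 | step 11 | (8S,9R)-9-(1,3,2-benzodioxaborol-2-yloxy)-8-[(8Z)-heptadec-8-en-1-yl]-8-[(triethylsilyl)oxy]-1,5-dithiaspiro[5.5]undec-10-ene | CCCCCCCC/C=C\CCCCCCC[C@]1(O[Si](CC)(CC)CC)CC2(SCCCS2)C=C[C@H]1OB3Oc4ccccc4O3
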